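**Assumption:** the C8–C6'' biaryl axis is hindered, but the given structure carries no descriptor for it, so the target is taken as the racemate about this axis and no atropselective step is planned.

## The problem

The target is a biflavone in which C8 of an acacetin unit (5,7-dihydroxy-4'-methoxyflavone) is bonded to C6'' of an apigenin unit (5'',7'',4'''-trihydroxyflavone); it has no stereocentre. The C8–C6'' bond joins two phloroglucinol-type rings and is flanked by four oxygen-bearing carbons (C7, C8a, C5'', C7''), so any reaction that forms it between two finished rings meets the full penalty of a tetra-ortho-oxygenated biaryl. Each ring A has two nucleophilic CH positions (C6 and C8) of similar reactivity, yet the acacetin unit must be joined at C8 and the apigenin unit at C6''. In addition, 6- and 8-substituted 5,7-dihydroxyflavones interconvert by opening of the pyrone ring (Wessely–Moser rearrangement), so the regiochemistry is secure only if the position of the pyran oxygen is never in question. The two B rings differ by one methyl group (4'-OMe against 4'''-OH), so global demethylation is excluded and every protecting group must be removable beside an aryl methyl ether. The γ-pyrone rings are opened by hydroxide or alkoxide on heating, which argues for unmasking the phenols last and under neutral conditions. The feature that opens a different route is ring A of the apigenin unit: read as the enol of a cyclohexane-1,3,5-trione, its C6'' is the α-carbon between the carbonyl carbons C5'' and C7'', its C8'' is the α-carbon between C7'' and C8a'', and C8a''=C4a'' with O1'' is the enol-ether edge of the γ-pyrone ring C. Ring A is therefore the product of two Claisen condensations between an arylacetic ester (C6'' with its aryl group, and C7'') and a 2-methyl-4-pyranone-3-carboxylate (C8'', C8a'', C4a'', C5''), and in that reading the hindered biaryl bond is only the bond between an ester α-carbon and its aryl substituent.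

## Retrosynthesis

**14 to 13.** The target 14 is traced to its tribenzyl ether 13 (O5, O7 and O4''' benzylated; 5''-OH and 7''-OH free). Benzyl is the one common phenol protecting group that is removed by hydrogenolysis without touching the 4'-methyl ether or the pyrones. No skeletal bond is cut here.

**13 to 5 and 11 (key disconnection).** Two bonds of ring A of the apigenin unit are cut: C7''–C8'' and C5''–C6''. This gives ethyl (flavon-8-yl)acetate 5, which carries C6'' and C7'', and the monocyclic pyrone ester 11, which carries C8'', C8a'', C4a'', C5'' and the complete rings B and C of the apigenin unit. The keto ester 12 lies between them. Against the neighbouring cut at C8–C6'', this one never forms a bond between two hindered sp2 centres. Against the classical cut through ring C of the apigenin unit (O1''–C2''), it avoids an acylphloroglucinol whose two ortho hydroxyls would compete and give 6- and 8-aryl isomers. The precursors are far simpler than 13: a flavone with a CH2CO2Et side chain and a trisubstituted pyrone, neither containing a crowded bond. The forward reaction must carry out both Claisen condensations as C-acylations while leaving the pyrone ring of 11 closed, because that ring fixes O1''.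

**5 to 3 and 4, then 3 to 2 to 1.** The C8–CH2 bond of 5 is cut to the 8-iodide 3 and the zinc enolate 4. Iodide 3 comes from commercial acacetin 1 by benzylation (2) and iodination. Acacetin supplies all three rings of its unit with the 4'-methyl ether in place, so B-ring differentiation is bought, not made. With both A-ring oxygens alkylated, electrophiles go to C8, so one regioselective substitution is enough. The same Claisen reading applies to C8 of the acacetin unit, but since that unit is commercial its ring A is not built.

**11 to 7 and 8, then 7 to 6.** The pyrone 11 is cut at O1''–C2'' and C4''–C4a'' to the arylpropiolic acid 7 and ethyl acetoacetate 8. The acid chloride 9 and the acyclic C-acylation product 10 lie on the way. This is the classical alkynoyl chloride and acetoacetate route to 4-pyranone-3-carboxylates. It delivers the methyl group (C8'') and the ester (C5'') on adjacent carbons of the pyrone. Acid 7 comes from commercial alkyne 6 by carboxylation.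

## Roads not taken

**Alternative 1:** the most obvious cut is the C8–C6'' bond between two finished flavones. The forward key step would be a Suzuki–Miyaura coupling of iodide 3 with the 6-boronate A1 of tri-O-benzylapigenin (or with boron and iodine exchanged), giving the pentabenzyl ether A2, followed by hydrogenolysis. The chosen plan is better for three reasons. The coupling makes the bond where it is most hindered, with four ortho oxygen substituents, an electron-rich di-ortho-oxygenated arylboron prone to protodeboronation and an electron-rich iodide slow in oxidative addition. A1 needs its own sequence of selective benzylation, C6 iodination, 5-O-benzylation and borylation, so two regioselective halogenations are needed where the chosen route needs one. In the chosen plan the same bond is made as an unhindered aryl–CH2 bond (step 3) and becomes a biaryl bond only when ring A aromatizes.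

**Alternative 2:** the same bond could be cut without prefunctionalization, as a dehydrogenative cross-coupling of acacetin 1 with apigenin A3, for example by anodic oxidation at a boron-doped diamond electrode in hexafluoroisopropanol. It would be a single step to 14. However, four nucleophilic positions (C6, C8, C6'', C8'') of nearly equal reactivity and two partners of nearly equal oxidation potential are present. Homodimers and regioisomeric cross-dimers such as the 8,8''-linked isomer A4 would form beside 14, and the free B-ring phenol of A3 adds C–O coupling. Nothing in either substrate directs the coupling to C8 of one and C6'' of the other, whereas the chosen plan decides both positions by construction.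

**Alternative 3:** both pyrone rings could be cut to leave the biaryl core. 2,2',4,4',6,6'-Hexamethoxybiphenyl A5 (oxidative dimerization of 1,3,5-trimethoxybenzene) would be bis-acetylated to A6 and carried through two flavone annulations (Baker–Venkataraman or chalcone cyclization). The core is C2-symmetric and the target is not. One ring must close through the oxygen next to the biaryl bond (8-linked) and the other through the distal oxygen (6''-linked), and the two acetyl groups must receive different aroyl partners. This requires several selective mono-demethylations. The final global demethylation would also cleave the 4'-methyl ether, and acidic demethylation invites Wessely–Moser scrambling. The chosen plan fixes the pyran oxygen before ring A exists.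

Key step: step 6

## Route

Step 1
Reactants: 1 acacetin (5,7-dihydroxy-2-(4-methoxyphenyl)-4H-chromen-4-one)
Product: 2 5,7-bis(benzyloxy)-2-(4-methoxyphenyl)-4H-chromen-4-one
Conditions: BnBr (3 equiv), K2CO3, DMF, 80 °C
Reagents that add atoms: benzyl bromide, BrCc1ccccc1
Why: Williamson etherification; the 7-OH alkylates readily and the chelated 5-OH follows with excess bromide in warm DMF; benzyl is chosen because it is later removed without touching the 4'-methyl ether.

Step 2
Reactants: 2 5,7-bis(benzyloxy)-2-(4-methoxyphenyl)-4H-chromen-4-one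
Product: 3 5,7-bis(benzyloxy)-8-iodo-2-(4-methoxyphenyl)-4H-chromen-4-one
Conditions: N-iodosuccinimide, CF3CO2H (cat.), MeCN, rt
Reagents that add atoms: N-iodosuccinimide, IN1C(=O)CCC1=O
Why: Electrophilic aromatic iodination; 5,7-dialkoxyflavones are known to react at C8 (ortho to 7-OBn and O1, para to 5-OBn), C6 lies between two benzyloxy groups, and ring B is deactivated by the pyrone.

Step 3
Reactants: 3 5,7-bis(benzyloxy)-8-iodo-2-(4-methoxyphenyl)-4H-chromen-4-one; 4 (2-ethoxy-2-oxoethyl)zinc bromide
Product: 5 ethyl 2-[5,7-bis(benzyloxy)-2-(4-methoxyphenyl)-4-oxo-4H-chromen-8-yl]acetate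
Conditions: Pd2(dba)3 (2.5 mol %), XPhos (10 mol %), THF, 65 °C
Reagents that add atoms: none
Why: Palladium-catalysed α-arylation of a zinc ester enolate (Reformatsky–Negishi coupling); the neutral organozinc tolerates the flavone carbonyl, and the bulky biarylphosphine on zerovalent palladium supports oxidative addition and reductive elimination at the di-ortho-substituted iodide.

Step 4
Reactants: 6 1-(benzyloxy)-4-ethynylbenzene
Product: 7 3-[4-(benzyloxy)phenyl]prop-2-ynoic acid
Conditions: n-BuLi, THF, −78 °C; CO2; then 1 M HCl
Reagents that add atoms: carbon dioxide, O=C=O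
Why: Deprotonation of the terminal alkyne and carboxylation of the lithium acetylide, a standard route to arylpropiolic acids.

Step 5
Reactants: 7 3-[4-(benzyloxy)phenyl]prop-2-ynoic acid; 8 ethyl acetoacetate
Product: 11 ethyl 6-[4-(benzyloxy)phenyl]-2-methyl-4-oxo-4H-pyran-3-carboxylate, via acid chloride 9 (not isolated), via acyclic ynone keto ester 10 (not isolated)
Conditions: (COCl)2, DMF (cat.), CH2Cl2, 0 °C to rt, evaporation; then 8, MgCl2, pyridine, CH2Cl2, 0 °C to rt; then Et3N, rt
Reagents that add atoms: none
Why: C-acylation of the magnesium chelate of a β-keto ester by an acid chloride, then 6-endo-dig oxa-Michael addition of the acetyl enol oxygen to the ynone; this classical alkynoyl chloride and acetoacetate route fixes O1'', the aryl group at C2'', C4''=O, the ester at C4a'' and the methyl group at C8a'' of the apigenin unit.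

Step 6
Reactants: 5 ethyl 2-[5,7-bis(benzyloxy)-2-(4-methoxyphenyl)-4-oxo-4H-chromen-8-yl]acetate; 11 ethyl 6-[4-(benzyloxy)phenyl]-2-methyl-4-oxo-4H-pyran-3-carboxylate
Product: 13 5,7-bis(benzyloxy)-8-{2-[4-(benzyloxy)phenyl]-5,7-dihydroxy-4-oxo-4H-chromen-6-yl}-2-(4-methoxyphenyl)-4H-chromen-4-one, via keto ester 12 (not isolated)
Conditions: 11 (1.2 equiv), LiN(SiMe3)2 (1.3 equiv), THF, −78 °C; then 5 (1.0 equiv), −78 to −20 °C; then LiN(SiMe3)2 (2.5 equiv), −20 to 25 °C; then 1 M HCl
Reagents that add atoms: none
Why: Proposed new method: the lateral dienolate of 11 (the C8'' methyl group is acidified by the vinylogous C4'' ketone and the C5'' ester) should attack the unhindered CH2CO2Et carbonyl of 5 in a crossed Claisen condensation (C8''–C7'' bond) to give keto ester 12 as its enolate; a second deprotonation at the doubly activated benzylic C6'' then closes ring A of the apigenin unit by a Dieckmann-type attack on the C5'' ester (C6''–C5'' bond, 6-enolendo-exo-trig), and loss of ethoxide with tautomerization gives the aromatic 5'',7''-diphenoxide, the thermodynamic sink, which is protonated on work-up. The closest known reaction type is the toluate-anion (Staunton–Weinreb-type) Claisen–Dieckmann annulation of ortho-toluate anions with esters to naphthalene-1,3-diols, together with lateral acylation of 2-methyl-4-pyranones and the Claisen folding of polyketo esters to acylphloroglucinols; new is their combination on a γ-pyrone-3-carboxylate with a flavonylacetate as the two-carbon partner. Both partners are an ester with an acidic CH, so the alternative order (C6'' enolate of 5 on the C5'' ester first, then C8'' on C7'') converges on the same six-membered ring. No stereocentre is formed, and the biaryl axis arises in racemic form when C6'' becomes sp2. The selectivity needed is regiochemical, aryl at C6'' and not at C8'', and the substrate secures it: O1'' and the C4a''=C8a'' bond are already in place in the intact pyrone ring of 11, so the ring oxygen cannot change places with the 5''-oxygen as it can when an acylphloroglucinol diketone is cyclized, and the only electrophile within reach of the C6'' carbanion is the C5'' ester. An amide base in THF at low temperature is specified, not an alkoxide in alcohol, so that the pyrone is deprotonated faster than it is opened, and 11 is fully enolized before 5 is added so that neither ester self-condenses.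

Step 7
Reactants: 13 5,7-bis(benzyloxy)-8-{2-[4-(benzyloxy)phenyl]-5,7-dihydroxy-4-oxo-4H-chromen-6-yl}-2-(4-methoxyphenyl)-4H-chromen-4-one
Product: 14 5,7-dihydroxy-8-[5,7-dihydroxy-2-(4-hydroxyphenyl)-4-oxo-4H-chromen-6-yl]-2-(4-methoxyphenyl)-4H-chromen-4-one
Conditions: H2 (1 atm), Pd/C (10 wt %), THF–MeOH, rt
Reagents that add atoms: none
Why: Hydrogenolysis of the three benzyl ethers; the aryl methyl ether is inert, and the C2=C3 bonds of the two flavones, as aryl-conjugated vinylogous esters, should not be reduced at 1 atm and room temperature.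

## Compound list

1 | acacetin, 5,7-dihydroxy-2-(4-methoxyphenyl)-4H-chromen-4-one | COc1ccc(cc1)-c1cc(=O)c2c(O)cc(O)cc2o1 | starting material
2 | 5,7-bis(benzyloxy)-2-(4-methoxyphenyl)-4H-chromen-4-one | COc1ccc(cc1)-c1cc(=O)c2c(OCc3ccccc3)cc(OCc3ccccc3)cc2o1 | intermediate
3 | 5,7-bis(benzyloxy)-8-iodo-2-(4-methoxyphenyl)-4H-chromen-4-one | COc1ccc(cc1)-c1cc(=O)c2c(OCc3ccccc3)cc(OCc3ccccc3)c(I)c2o1 | intermediate
4 | (2-ethoxy-2-oxoethyl)zinc bromide | CCOC(=O)C[Zn]Br | starting material
5 | ethyl 2-[5,7-bis(benzyloxy)-2-(4-methoxyphenyl)-4-oxo-4H-chromen-8-yl]acetate | CCOC(=O)Cc1c(OCc2ccccc2)cc(OCc2ccccc2)c2c(=O)cc(oc12)-c1ccc(OC)cc1 | intermediate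
6 | 1-(benzyloxy)-4-ethynylbenzene | C#Cc1ccc(OCc2ccccc2)cc1 | starting material
7 | 3-[4-(benzyloxy)phenyl]prop-2-ynoic acid | OC(=O)C#Cc1ccc(OCc2ccccc2)cc1 | intermediate
8 | ethyl acetoacetate (ethyl 3-oxobutanoate) | CCOC(=O)CC(C)=O | starting material
9 | 3-[4-(benzyloxy)phenyl]prop-2-ynoyl chloride | ClC(=O)C#Cc1ccc(OCc2ccccc2)cc1 | intermediate
10 | ethyl 2-acetyl-5-[4-(benzyloxy)phenyl]-3-oxopent-4-ynoate | CCOC(=O)C(C(C)=O)C(=O)C#Cc1ccc(OCc2ccccc2)cc1 | intermediate
11 | ethyl 6-[4-(benzyloxy)phenyl]-2-methyl-4-oxo-4H-pyran-3-carboxylate | CCOC(=O)c1c(C)oc(cc1=O)-c1ccc(OCc2ccccc2)cc1 | intermediate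
12 | ethyl 6-[4-(benzyloxy)phenyl]-2-{3-[5,7-bis(benzyloxy)-2-(4-methoxyphenyl)-4-oxo-4H-chromen-8-yl]-2-oxopropyl}-4-oxo-4H-pyran-3-carboxylate | CCOC(=O)c1c(CC(=O)Cc2c(OCc3ccccc3)cc(OCc3ccccc3)c3c(=O)cc(oc23)-c2ccc(OC)cc2)oc(cc1=O)-c1ccc(OCc2ccccc2)cc1 | intermediate
13 | 5,7-bis(benzyloxy)-8-{2-[4-(benzyloxy)phenyl]-5,7-dihydroxy-4-oxo-4H-chromen-6-yl}-2-(4-methoxyphenyl)-4H-chromen-4-one (racemic about the C8–C6'' axis) | COc1ccc(cc1)-c1cc(=O)c2c(OCc3ccccc3)cc(OCc3ccccc3)c(c2o1)-c1c(O)cc2oc(cc(=O)c2c1O)-c1ccc(OCc2ccccc2)cc1 | intermediate
14 | 5,7-dihydroxy-8-[5,7-dihydroxy-2-(4-hydroxyphenyl)-4-oxo-4H-chromen-6-yl]-2-(4-methoxyphenyl)-4H-chromen-4-one (racemic about the C8–C6'' axis) | COc1ccc(cc1)-c1cc(=O)c2c(O)cc(O)c(c2o1)-c1c(O)cc2oc(cc(=O)c2c1O)-c1ccc(O)cc1 | target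

## Step count and least certain steps

Total step count: 7. Longest linear sequence: 5 steps (steps 1, 2, 3, 6, 7); the second branch (steps 4, 5) joins at step 6.

**Step 6 (key step, proposed new method).**
- Proton transfer may win over carbon–carbon bond formation, because 5 is itself enolizable at C6'' and the dienolate of 11 can act as a base.
- The C7'' enolate oxygen of 12 may be acylated by the C5'' ester in place of C-acylation at C6''.
- The second ring closure may stall because C6'' is shielded by the two ortho substituents of the flavonyl group.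
- On warming, liberated ethoxide may open the pyrone ring, which would cost the regiochemical lock.

Fallback by known chemistry, setting out from iodide 3 and returning at 14: Miyaura borylation of 3 (B2pin2, PdCl2(dppf), KOAc, dioxane, 90 °C) gives 5,7-bis(benzyloxy)-2-(4-methoxyphenyl)-8-(4,4,5,5-tetramethyl-1,3,2-dioxaborolan-2-yl)-4H-chromen-4-one F1. Commercial apigenin (A3) is benzylated at O7 and O4' only (BnBr, K2CO3, acetone, reflux; the chelated 5-OH stays free) to 7-(benzyloxy)-2-[4-(benzyloxy)phenyl]-5-hydroxy-4H-chromen-4-one F2. This is iodinated ortho to the free 5-OH (benzyltrimethylammonium dichloroiodate, CaCO3, CH2Cl2–MeOH) to 7-(benzyloxy)-2-[4-(benzyloxy)phenyl]-5-hydroxy-6-iodo-4H-chromen-4-one F3. Suzuki–Miyaura coupling of F1 with F3 (Pd(OAc)2, SPhos, K3PO4, toluene–water, 100 °C) gives 5,7-bis(benzyloxy)-8-{7-(benzyloxy)-2-[4-(benzyloxy)phenyl]-5-hydroxy-4-oxo-4H-chromen-6-yl}-2-(4-methoxyphenyl)-4H-chromen-4-one F4. Hydrogenolysis under the conditions of step 7 then gives 14.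

**Step 3.** Oxidative addition and reductive elimination at the electron-rich, di-ortho-substituted iodide may be slow, so that reduction of the carbon–iodine bond and homocoupling of the zinc enolate take over. Fallback that replaces cross-coupling by a sigmatropic rearrangement, setting out from 1 and returning at 5 (it also bypasses steps 1 and 2):
- Selective 7-O-allylation (allyl bromide, K2CO3, acetone) gives 7-(allyloxy)-5-hydroxy-2-(4-methoxyphenyl)-4H-chromen-4-one F5.
- Aromatic Claisen rearrangement (N,N-diethylaniline, 190 °C), which in 7-allyloxyflavones goes mainly to C8, gives 8-allyl-5,7-dihydroxy-2-(4-methoxyphenyl)-4H-chromen-4-one F6.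
- Benzylation as in step 1 gives 8-allyl-5,7-bis(benzyloxy)-2-(4-methoxyphenyl)-4H-chromen-4-one F7.
- Lemieux–Johnson cleavage (OsO4 cat., NaIO4, 2,6-lutidine, dioxane–water) gives 2-[5,7-bis(benzyloxy)-2-(4-methoxyphenyl)-4-oxo-4H-chromen-8-yl]acetaldehyde F8.
- Pinnick oxidation (NaClO2, NaH2PO4, 2-methyl-2-butene) gives 2-[5,7-bis(benzyloxy)-2-(4-methoxyphenyl)-4-oxo-4H-chromen-8-yl]acetic acid F9.
- Esterification (EtI, K2CO3, DMF) gives 5.

**Step 5.** O-acylation of the ambident enolate, and conjugate addition of pyridine, chloride or the enolate carbon to the alkynoyl chloride or the ynone, may compete with C-acylation and lead away from the 4-pyranone. Fallback that replaces the metal enolate by a neutral enamine, which acylates at carbon, setting out from 8 (and 7) and returning at 11: condensation of 8 with pyrrolidine (toluene, reflux, water separator) gives ethyl (E)-3-(pyrrolidin-1-yl)but-2-enoate F10. C-acylation of F10 with acid chloride 9, made from 7 as in step 5 (Et3N, CH2Cl2, 0 °C), gives ethyl 5-[4-(benzyloxy)phenyl]-3-oxo-2-[1-(pyrrolidin-1-yl)ethylidene]pent-4-ynoate F11. Aqueous HCl in THF hydrolyses the enamine to 10, which closes to 11.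

**Step 7.** Partial reduction of the C2=C3 bonds, or incomplete cleavage through poor solubility and strong adsorption of the polyphenol on the catalyst, may occur. Fallback that replaces reduction by Lewis-acid cleavage, from 13 directly to 14: BCl3 with pentamethylbenzene as cation scavenger, CH2Cl2, −78 °C, conditions under which aryl benzyl ethers are cleaved and aryl methyl ethers are kept. This fallback makes no new compound (F0).

## Further compounds

F1 | step 6 | 5,7-bis(benzyloxy)-2-(4-methoxyphenyl)-8-(4,4,5,5-tetramethyl-1,3,2-dioxaborolan-2-yl)-4H-chromen-4-one | COc1ccc(cc1)-c1cc(=O)c2c(OCc3ccccc3)cc(OCc3ccccc3)c(B3OC(C)(C)C(C)(C)O3)c2o1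
F2 | step 6 | 7-(benzyloxy)-2-[4-(benzyloxy)phenyl]-5-hydroxy-4H-chromen-4-one | Oc1cc(OCc2ccccc2)cc2oc(cc(=O)c12)-c1ccc(OCc2ccccc2)cc1
F3 | step 6 | 7-(benzyloxy)-2-[4-(benzyloxy)phenyl]-5-hydroxy-6-iodo-4H-chromen-4-one | Oc1c(I)c(OCc2ccccc2)cc2oc(cc(=O)c12)-c1ccc(OCc2ccccc2)cc1
F4 | step 6 | 5,7-bis(benzyloxy)-8-{7-(benzyloxy)-2-[4-(benzyloxy)phenyl]-5-hydroxy-4-oxo-4H-chromen-6-yl}-2-(4-methoxyphenyl)-4H-chromen-4-one | COc1ccc(cc1)-c1cc(=O)c2c(OCc3ccccc3)cc(OCc3ccccc3)c(c2o1)-c1c(OCc2ccccc2)cc2oc(cc(=O)c2c1O)-c1ccc(OCc2ccccc2)cc1
F5 | step 3 | 7-(allyloxy)-5-hydroxy-2-(4-methoxyphenyl)-4H-chromen-4-one | COc1ccc(cc1)-c1cc(=O)c2c(O)cc(OCC=C)cc2o1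
F6 | step 3 | 8-allyl-5,7-dihydroxy-2-(4-methoxyphenyl)-4H-chromen-4-one | COc1ccc(cc1)-c1cc(=O)c2c(O)cc(O)c(CC=C)c2o1
F7 | step 3 | 8-allyl-5,7-bis(benzyloxy)-2-(4-methoxyphenyl)-4H-chromen-4-one | COc1ccc(cc1)-c1cc(=O)c2c(OCc3ccccc3)cc(OCc3ccccc3)c(CC=C)c2o1
F8 | step 3 | 2-[5,7-bis(benzyloxy)-2-(4-methoxyphenyl)-4-oxo-4H-chromen-8-yl]acetaldehyde | COc1ccc(cc1)-c1cc(=O)c2c(OCc3ccccc3)cc(OCc3ccccc3)c(CC=O)c2o1
F9 | step 3 | 2-[5,7-bis(benzyloxy)-2-(4-methoxyphenyl)-4-oxo-4H-chromen-8-yl]acetic acid | COc1ccc(cc1)-c1cc(=O)c2c(OCc3ccccc3)cc(OCc3ccccc3)c(CC(O)=O)c2o1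
F10 | step 5 | ethyl (E)-3-(pyrrolidin-1-yl)but-2-enoate | CCOC(=O)/C=C(\C)N1CCCC1
F11 | step 5 | ethyl 5-[4-(benzyloxy)phenyl]-3-oxo-2-[1-(pyrrolidin-1-yl)ethylidene]pent-4-ynoate | CCOC(=O)C(C(=O)C#Cc1ccc(OCc2ccccc2)cc1)=C(C)N1CCCC1
F0 | step 7 | none | none
A1 | alternative 1 | 5,7-bis(benzyloxy)-2-[4-(benzyloxy)phenyl]-6-(4,4,5,5-tetramethyl-1,3,2-dioxaborolan-2-yl)-4H-chromen-4-one | CC1(C)OB(OC1(C)C)c1c(OCc2ccccc2)cc2oc(cc(=O)c2c1OCc1ccccc1)-c1ccc(OCc2ccccc2)cc1
A2 | alternative 1 | 5,7-bis(benzyloxy)-8-{5,7-bis(benzyloxy)-2-[4-(benzyloxy)phenyl]-4-oxo-4H-chromen-6-yl}-2-(4-methoxyphenyl)-4H-chromen-4-one | COc1ccc(cc1)-c1cc(=O)c2c(OCc3ccccc3)cc(OCc3ccccc3)c(c2o1)-c1c(OCc2ccccc2)cc2oc(cc(=O)c2c1OCc1ccccc1)-c1ccc(OCc2ccccc2)cc1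
A3 | alternative 2 | apigenin, 5,7-dihydroxy-2-(4-hydroxyphenyl)-4H-chromen-4-one | Oc1ccc(cc1)-c1cc(=O)c2c(O)cc(O)cc2o1
A4 | alternative 2 | 8-[5,7-dihydroxy-2-(4-hydroxyphenyl)-4-oxo-4H-chromen-8-yl]-5,7-dihydroxy-2-(4-methoxyphenyl)-4H-chromen-4-one (8,8''-linked isomer) | COc1ccc(cc1)-c1cc(=O)c2c(O)cc(O)c(c2o1)-c1c(O)cc(O)c2c(=O)cc(oc12)-c1ccc(O)cc1
A5 | alternative 3 | 2,2',4,4',6,6'-hexamethoxybiphenyl | COc1cc(OC)c(c(OC)c1)-c1c(OC)cc(OC)cc1OC
A6 | alternative 3 | 3,3'-diacetyl-2,2',4,4',6,6'-hexamethoxybiphenyl | COc1cc(OC)c(C(C)=O)c(OC)c1-c1c(OC)cc(OC)c(C(C)=O)c1OC
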